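At early times Monday's and Friday's runs looked alike in percent: by 2.50 h they had reacted 12.1% and 10.7% of the two substrates together. You asked me for a quick number on the flask with 20 mM of each substrate.

| flask | left-handed substrate | right-handed substrate | coupling partner | free catalyst | racemization catalyst | added ligand | remark | time |
|---|---|---|---|---|---|---|---|---|
| Monday's | 28 mM | 28 mM | 80 mM | 0.40 mM | 1 mM | 4.4 mM | run made earlier |  |
| Friday's | 44 mM | 44 mM | 80 mM | 0.40 mM | 1 mM | 4.4 mM | run made earlier |  |
| flask | 20 mM | 20 mM | 80.0 mM | 0.40 mM | 1.0 mM | 4.4 mM |  | 8.0 h |

- Monday's (time / h: left-handed substrate / %, right-handed substrate / %, left-handed product / %): 2.50: 43.6, 44.3, 7.0; 5.00: 38.9, 40.9, 12.0; 8.00: 34.4, 38.4, 16.9; 10.0: 31.9, 35.3, 20.6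
- Friday's (time / h: left-handed substrate / %, right-handed substrate / %, left-handed product / %): 2.50: 43.9, 45.4, 6.4; 5.00: 38.8, 41.9, 12.2; 8.00: 35.7, 38.1, 16.5; 10.0: 31.8, 35.0, 19.9

(readings scatter by 0.5 percentage points)

- part of the left-handed substrate and right-handed substrate charged together that has reacted at 8.0 h
- excess of left-handed product over right-handed product in the product at 8.0 h
- excess of right-handed substrate over left-handed substrate among what is left of the two at 8.0 h

- free catalyst is single-handed; left-handed substrate and right-handed substrate are mirror images of each other, charged as a racemate, each of them at the stated concentration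
- an excess is the difference of the two amounts in percent of their sum
- an excess is below zero if the other one leads

I took the last readings, at 10.0 h: 32.8% had reacted on Monday's and 33.2% on Friday's. But equal percents hid a difference. Counting one coupling partner per substrate and taking the straight mean of start and end, I put mean [coupling partner] over the run at its charge minus the reacted fraction times the charged [left-handed substrate], so 70.8 mM on Monday's and less on Friday's, 65.4 mM.

I therefore replaced the falling partner by its mean. The logarithm of charged over remaining substrate, per hour, scaled by charged over mean [coupling partner], gave 0.0449 h⁻¹ and 0.0494 h⁻¹. Their mean is my charge constant, the pseudo-first-order constant of the summed substrates with the partner held at its charge and free catalyst at 0.40 mM: 0.0471 h⁻¹.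

For the flask, a first pass gave mean [coupling partner] 73.7 mM, and with it I reckoned 29.4% reacted at 8.0 h. The straight mean stood 0.340 mM from the time-mean of that curve.

Your forecast said 27.3%, 24% and 4.4%, holding the reaction “close to first order in substrate and hardly sensitive to partner depletion”. My c stood 2.1 percentage points above yours, and I reckoned neither excess.

The flask gave 29.6%, 21.8% and 5.17%, inside the forecast's margins and 0.20 points from my c.

    racemization catalyst → spent catalyst (k = 0.00690 min⁻¹)
    left-handed substrate + racemization catalyst ⇌ right-handed substrate + racemization catalyst, rate k2*[racemization catalyst]*[left-handed substrate] forward; the back reaction follows from the equilibrium constant (k = 9.40 M⁻¹ min⁻¹)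
    coupling partner + free catalyst + left-handed substrate → free catalyst + left-handed product (k = 31.0 M⁻² min⁻¹)
    racemization catalyst + added ligand ⇌ idle complex (K = 120 M⁻¹, k = 0.140 M⁻¹ min⁻¹)
    coupling partner + free catalyst + right-handed substrate → free catalyst + right-handed product (k = 19.0 M⁻² min⁻¹)

In the flask the coupling partner's half-life by the left-handed step stood at 56 h at 3.44 h, longer than the 8.0 h of the run, and 85% of its charge remained at the end. Multiplied by 4.00 for the neighbour flask with 1.6 mM of free catalyst and reckoned the same way, 0.0471 h⁻¹ gave 70.3%, and that neighbour flask reached 69.2%.

The runs come from a simulation for substances that don't exist, noise included.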